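The 14-membered carbocycle (ring atoms C1–C14, C1 being the stereocentre) is cut at the C4–C5 single bond beside the trisubstituted C3=C4 alkene. Across that alkene the hydroxymethyl group on C4 is trans, and ring carbon C5 cis, to C2: the arrangement obtained when the iodine of a (Z)-2-iodoallylic ether is replaced by carbon with retention. A single intramolecular alkylzinc–alkenyl iodide coupling therefore forms C4–C5, closes the macrocycle and delivers the C3=C4 geometry. Its precursor is an acyclic (R)-configured pentaene with the (Z)-alkenyl iodide at C4, a primary iodide at C5 and a silyl ether, assembled from three fragments; C1 and the iodoalkene arrive together in an Evans alkylation.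

Key step: step 19

Remark: atom labels used below: C1 is the ring stereocentre, the ring alkenes are C3=C4 (C4 carries CH2OH), C7=C8 and C11=C12, C14 closes the ring back to C1, and C15 is the exocyclic alkene carbon on C1; acyclic intermediates keep these labels, and 1, 5, 8, 17 and 26 are taken as commercial.

Step 1
Reactants: 1 hex-5-yn-1-ol
Product: 3 (E)-6-iodo-5-methylhex-5-en-1-ol, via alkenylalane 2 (not isolated)
Conditions: AlMe3 (3 equiv), Cp2ZrCl2 (0.25 equiv), CH2Cl2, 0 °C to rt; then I2, THF, −30 to 0 °C
Reagents that add atoms: trimethylaluminium, C[Al](C)C; iodine, [I][I]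
Why: Zirconium-catalysed carboalumination (Negishi methylalumination) adds CH3 and aluminium syn across the terminal alkyne with aluminium on the terminal carbon, and iodinolysis with retention should give the (E)-alkenyl iodide that later fixes the C11=C12 geometry.

Step 2
Reactants: 3 (E)-6-iodo-5-methylhex-5-en-1-ol
Product: 4 (E)-6-iodo-5-methylhex-5-enoic acid
Conditions: TEMPO (cat.), PhI(OAc)2, MeCN/H2O, rt
Reagents that add atoms: water, O
Why: Nitroxyl-catalysed oxidation of a primary alcohol through the aldehyde hydrate to the carboxylic acid is mild enough to leave the alkenyl iodide untouched.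

Step 3
Reactants: 4 (E)-6-iodo-5-methylhex-5-enoic acid; 5 (S)-4-benzyloxazolidin-2-one
Product: 7 (S)-4-benzyl-3-[(E)-6-iodo-5-methylhex-5-enoyl]oxazolidin-2-one, via mixed pivalic anhydride 6 (not isolated)
Conditions: t-BuCOCl, Et3N, THF, −20 °C; then 5, LiCl, rt
Reagents that add atoms: none
Why: N-acylation of the oxazolidinone by the mixed pivalic anhydride, attacked at its less hindered carbonyl, is the standard way of attaching an Evans auxiliary.

Step 4
Reactants: 8 3-methylanisole
Product: 9 1-methoxy-5-methylcyclohexa-1,4-diene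
Conditions: Li, NH3 (l), t-BuOH, THF, −78 to −33 °C
Reagents that add atoms: none
Why: Birch reduction of an anisole gives the unconjugated 1,4-diene with methoxy and methyl on the two remaining double bonds, so the future C7=C8 alkene is held cis inside a six-membered ring.

Step 5
Reactants: 9 1-methoxy-5-methylcyclohexa-1,4-diene
Product: 11 methyl (Z)-6-hydroxy-3-methylhex-3-enoate, via aldehyde ester 10 (not isolated)
Conditions: O3 (1 equiv), CH2Cl2/MeOH, −78 °C; Me2S; then NaBH4, 0 °C
Reagents that add atoms: ozone, [O-][O+]=O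
Why: Chemoselective ozonolysis of the electron-rich enol ether double bond (the trisubstituted alkene reacts more slowly) followed by borohydride reduction of the aldehyde should give the hydroxy ester with the ring-derived (Z)-alkene intact.

Step 6
Reactants: 11 methyl (Z)-6-hydroxy-3-methylhex-3-enoate
Product: 12 methyl (Z)-6-chloro-3-methylhex-3-enoate
Conditions: PPh3, N-chlorosuccinimide, CH2Cl2, 0 °C to rt
Reagents that add atoms: N-chlorosuccinimide, O=C1CCC(=O)N1Cl
Why: Appel-type chlorination replaces the primary hydroxyl by SN2 attack on the alkoxyphosphonium ion and gives a chloride that acts as a masked C5 iodide, inert to the zinc, palladium, enolate and Grignard steps that follow.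

Step 7
Reactants: 12 methyl (Z)-6-chloro-3-methylhex-3-enoate
Product: 13 (Z)-6-chloro-3-methylhex-3-en-1-ol
Conditions: i-Bu2AlH (2.5 equiv), CH2Cl2, −78 to 0 °C
Reagents that add atoms: none
Why: Ester reduction by the aluminium hydride (two hydride transfers via the aldehyde) gives the primary alcohol at low temperature without touching the alkyl chloride or moving the β,γ-alkene into conjugation.

Step 8
Reactants: 13 (Z)-6-chloro-3-methylhex-3-en-1-ol
Product: 14 (Z)-6-chloro-1-iodo-3-methylhex-3-ene
Conditions: PPh3, I2, imidazole, CH2Cl2, 0 °C to rt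
Reagents that add atoms: iodine, [I][I]
Why: Appel iodination replaces the primary hydroxyl by iodide through SN2 attack on the alkoxyphosphonium ion, giving the C10 iodide into which zinc inserts in preference to the chloride.

Step 9
Reactants: 14 (Z)-6-chloro-1-iodo-3-methylhex-3-ene; 7 (S)-4-benzyl-3-[(E)-6-iodo-5-methylhex-5-enoyl]oxazolidin-2-one
Product: 16 (S)-4-benzyl-3-[(5E,9Z)-12-chloro-5,9-dimethyldodeca-5,9-dienoyl]oxazolidin-2-one, via alkylzinc iodide 15 (not isolated)
Conditions: Zn dust (activated with BrCH2CH2Br, Me3SiCl), THF, 40 °C; then 7, Pd(PPh3)4 (5 mol%), THF, rt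
Reagents that add atoms: none
Why: Zinc inserts only into the primary C–I bond, and Negishi coupling of the homoallylic alkylzinc iodide with the (E)-alkenyl iodide forms C10–C11 with retention of both alkene geometries while the imide is tolerated by the organozinc.

Step 10
Reactants: 17 but-2-yne-1,4-diol
Product: 18 4-[(tert-butyldimethylsilyl)oxy]but-2-yn-1-ol
Conditions: NaH (1 equiv), THF, 0 °C; then t-BuMe2SiCl (1 equiv), rt
Reagents that add atoms: tert-butyldimethylsilyl chloride, CC(C)(C)[Si](C)(C)Cl
Why: Monosilylation of the sparingly soluble monosodium alkoxide of a symmetrical diol should protect one hydroxyl only and leave the other free to direct the next step.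

Step 11
Reactants: 18 4-[(tert-butyldimethylsilyl)oxy]but-2-yn-1-ol
Product: 20 (Z)-4-[(tert-butyldimethylsilyl)oxy]-3-iodobut-2-en-1-ol, via cyclic alkenylalanate 19 (not isolated)
Conditions: NaAlH2(OCH2CH2OMe)2 (1.5 equiv), THF, 0 °C to rt; then I2, THF, −78 to 0 °C
Reagents that add atoms: iodine, [I][I]
Why: Alkoxide-directed trans-hydroalumination of the propargylic alcohol delivers hydride to the nearer alkyne carbon (future C3) and places aluminium on the distal carbon (future C4) in a five-membered alkenylalanate, and iodinolysis with retention should give the (Z)-iodoalkene with iodine cis to the CH2OH carbon (future C2).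

Step 12
Reactants: 20 (Z)-4-[(tert-butyldimethylsilyl)oxy]-3-iodobut-2-en-1-ol
Product: 21 (Z)-[(4-bromo-2-iodobut-2-en-1-yl)oxy](tert-butyl)dimethylsilane
Conditions: CBr4, PPh3, CH2Cl2, −20 to 0 °C
Reagents that add atoms: carbon tetrabromide, BrC(Br)(Br)Br
Why: Appel bromination converts the primary allylic alcohol into the allylic bromide by SN2 displacement at low temperature, which keeps the alkene geometry and the silyl ether.

Step 13
Reactants: 16 (S)-4-benzyl-3-[(5E,9Z)-12-chloro-5,9-dimethyldodeca-5,9-dienoyl]oxazolidin-2-one; 21 (Z)-[(4-bromo-2-iodobut-2-en-1-yl)oxy](tert-butyl)dimethylsilane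
Product: 23 (S)-4-benzyl-3-[(2R,5E,9Z)-2-{(Z)-4-[(tert-butyldimethylsilyl)oxy]-3-iodobut-2-en-1-yl}-12-chloro-5,9-dimethyldodeca-5,9-dienoyl]oxazolidin-2-one, via sodium enolate 22 (not isolated)
Conditions: NaN(SiMe3)2 (1.1 equiv), THF, −78 °C; then 21 (2 equiv), −78 to −40 °C
Reagents that add atoms: none
Why: Evans asymmetric alkylation, in which the chelated (Z)-sodium enolate of the (S)-benzyl oxazolidinone imide is attacked by the reactive prenyl-like allylic bromide on the face opposite the benzyl group, should set C1 as (R) and deliver C2–C4 with the (Z)-iodoalkene already in place.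

Step 14
Reactants: 23 alkylated imide
Product: 24 (2R,5E,9Z)-2-{(Z)-4-[(tert-butyldimethylsilyl)oxy]-3-iodobut-2-en-1-yl}-12-chloro-5,9-dimethyldodeca-5,9-dienoic acid
Conditions: LiOH, H2O2, THF/H2O, 0 °C; aq. Na2SO3; 1 M HCl
Reagents that add atoms: hydrogen peroxide, OO
Why: Hydroperoxide anion attacks the exocyclic imide carbonyl selectively (standard removal of an oxazolidinone auxiliary) and sulfite reduces the peracid, under conditions that do not enolise C1 or affect the alkenyl iodide, silyl ether and alkyl chloride.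

Step 15
Reactants: 24 carboxylic acid
Product: 25 (2R,5E,9Z)-2-{(Z)-4-[(tert-butyldimethylsilyl)oxy]-3-iodobut-2-en-1-yl}-12-chloro-N-methoxy-N,5,9-trimethyldodeca-5,9-dienamide
Conditions: MeNH(OMe)·HCl, EDC·HCl, HOBt, i-Pr2NEt, CH2Cl2, 0 °C to rt
Reagents that add atoms: N,O-dimethylhydroxylamine hydrochloride, CNOC.Cl
Why: Carbodiimide amide coupling through the benzotriazolyl active ester gives the Weinreb amide of an α-branched acid that carries no N-acyl group and therefore should not racemise.

Step 16
Reactants: 25 Weinreb amide; 26 5-bromo-2-methylpent-2-ene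
Product: 28 (7R,10E,14Z)-7-{(Z)-4-[(tert-butyldimethylsilyl)oxy]-3-iodobut-2-en-1-yl}-17-chloro-2,10,14-trimethylheptadeca-2,10,14-trien-6-one, via Grignard reagent 27 (not isolated)
Conditions: 26, Mg, THF; then 25, THF, 0 °C; aq. NH4Cl
Reagents that add atoms: none
Why: Weinreb ketone synthesis, in which the homoprenyl Grignard reagent adds once to give a magnesium-chelated tetrahedral adduct that collapses to the ketone only on work-up, avoids over-addition and enolisation at C1 and leaves the alkenyl iodide and alkyl chloride alone at 0 °C.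

Step 17
Reactants: 28 ketone
Product: 29 tert-butyl{[(2Z,5R,8E,12Z)-15-chloro-2-iodo-8,12-dimethyl-5-(6-methylhepta-1,5-dien-2-yl)pentadeca-2,8,12-trien-1-yl]oxy}dimethylsilane
Conditions: Cp2Ti(μ-Cl)(μ-CH2)AlMe2 (1.3 equiv), pyridine, THF/toluene, −40 to 0 °C
Reagents that add atoms: μ-chloro-μ-methylene-bis(cyclopentadienyl)titanium dimethylaluminium, C[Al-]1(C)C[Ti]([Cl+]1)(C1C=CC=C1)C1C=CC=C1
Why: Tebbe methylenation through a titanium methylidene and an oxatitanacyclobutane converts the ketone into the C15 exocyclic methylene under non-basic conditions, which should preserve the adjacent C1 stereocentre.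

Step 18
Reactants: 29 chloro alkenyl iodide
Product: 30 tert-butyl{[(2Z,5R,8E,12Z)-2,15-diiodo-8,12-dimethyl-5-(6-methylhepta-1,5-dien-2-yl)pentadeca-2,8,12-trien-1-yl]oxy}dimethylsilane
Conditions: NaI (10 equiv), NaHCO3, butan-2-one, 80 °C, dark
Reagents that add atoms: sodium iodide, [Na+].[I-]
Why: Finkelstein halide exchange (SN2, driven by precipitation of NaCl) unmasks the primary C5 iodide while the alkenyl iodide and the silyl ether do not react.

Step 19
Reactants: 30 diiodide
Product: 32 tert-butyldimethylsilyl ether of the target, via alkylzinc iodide 31 (not isolated)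
Conditions: Zn dust (activated with BrCH2CH2Br, Me3SiCl), THF, 35 °C, decant from excess Zn; then addition over 12 h to PdCl2(dppf) (10 mol%, reduced in situ with i-Bu2AlH), THF/N-methylpyrrolidone, 60 °C, final concentration about 1 mM
Reagents that add atoms: none
Why: Activated zinc inserts into the primary sp3 C5–I bond of 30 (the sp2 C4–I bond does not insert in THF at this temperature) to give 31; zerovalent palladium then adds oxidatively to the C4–I bond with retention, the tethered C5–Zn group transmetalates and reductive elimination forms C4–C5. The closest known reaction type is the Negishi coupling of primary homoallylic alkylzinc halides with alkenyl iodides, the intermolecular route to 1,5-dienes, and its use for ring closure parallels B-alkyl Suzuki macrocyclisations. The 14-membered carbocycle is closed head to tail by sp3–sp2 bond formation through a 15-membered palladacycle, favoured over oligomerisation by slow addition into dilute catalyst and by the three alkenes that stiffen the tether. No stereocentre is created: C1 is remote and untouched, and the C3=C4 geometry is carried over stereospecifically from the (Z)-iodide. The step needs chemoselective zinc insertion, retention at C4 and reductive elimination faster than β-hydride loss; these rest on the sp3/sp2 iodide reactivity gap, the stereospecific oxidative addition–reductive elimination sequence and the wide-bite-angle bidentate dppf ligand, the silyl ether and the other alkenes being spectators.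

Step 20
Reactants: 32 tert-butyldimethylsilyl ether of the target
Product: 33 target alcohol
Conditions: n-Bu4NF, THF, 0 °C to rt
Reagents that add atoms: none
Why: Fluoride-induced desilylation, driven by the strong Si–F bond, frees the primary allylic alcohol without affecting the five alkenes or C1.

Compound list

1 | hex-5-yn-1-ol | C#CCCCCO | starting material
2 | dimethylaluminium (E)-6-(dimethylalumanyl)-5-methylhex-5-en-1-olate (alkenylalane) | C[Al](C)OCCCC/C(C)=C/[Al](C)C | intermediate
3 | (E)-6-iodo-5-methylhex-5-en-1-ol | OCCCC/C(C)=C/I | intermediate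
4 | (E)-6-iodo-5-methylhex-5-enoic acid | OC(=O)CCC/C(C)=C/I | intermediate
5 | (S)-4-benzyloxazolidin-2-one | O=C1OC[C@H](Cc2ccccc2)N1 | starting material
6 | (E)-6-iodo-5-methylhex-5-enoic pivalic anhydride | CC(C)(C)C(=O)OC(=O)CCC/C(C)=C/I | intermediate
7 | (S)-4-benzyl-3-[(E)-6-iodo-5-methylhex-5-enoyl]oxazolidin-2-one | O=C1OC[C@H](Cc2ccccc2)N1C(=O)CCC/C(C)=C/I | intermediate
8 | 3-methylanisole | COc1cccc(C)c1 | starting material
9 | 1-methoxy-5-methylcyclohexa-1,4-diene | COC1=CCC=C(C)C1 | intermediate
10 | methyl (Z)-3-methyl-6-oxohex-3-enoate | COC(=O)C/C(C)=C\CC=O | intermediate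
11 | methyl (Z)-6-hydroxy-3-methylhex-3-enoate | COC(=O)C/C(C)=C\CCO | intermediate
12 | methyl (Z)-6-chloro-3-methylhex-3-enoate | COC(=O)C/C(C)=C\CCCl | intermediate
13 | (Z)-6-chloro-3-methylhex-3-en-1-ol | OCC/C(C)=C\CCCl | intermediate
14 | (Z)-6-chloro-1-iodo-3-methylhex-3-ene | ICC/C(C)=C\CCCl | intermediate
15 | [(Z)-6-chloro-3-methylhex-3-en-1-yl]zinc iodide | I[Zn]CC/C(C)=C\CCCl | intermediate
16 | (S)-4-benzyl-3-[(5E,9Z)-12-chloro-5,9-dimethyldodeca-5,9-dienoyl]oxazolidin-2-one | O=C1OC[C@H](Cc2ccccc2)N1C(=O)CCC/C(C)=C/CC/C(C)=C\CCCl | intermediate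
17 | but-2-yne-1,4-diol | OCC#CCO | starting material
18 | 4-[(tert-butyldimethylsilyl)oxy]but-2-yn-1-ol | CC(C)(C)[Si](C)(C)OCC#CCO | intermediate
19 | sodium 3-{[(tert-butyldimethylsilyl)oxy]methyl}-2,2-bis(2-methoxyethoxy)-2,5-dihydro-1,2-oxaluminol-2-uide (cyclic alkenylalanate) | [Na+].COCCO[Al-]1(OCCOC)OCC=C1CO[Si](C)(C)C(C)(C)C | intermediate
20 | (Z)-4-[(tert-butyldimethylsilyl)oxy]-3-iodobut-2-en-1-ol | CC(C)(C)[Si](C)(C)OC/C(I)=C/CO | intermediate
21 | (Z)-[(4-bromo-2-iodobut-2-en-1-yl)oxy](tert-butyl)dimethylsilane | CC(C)(C)[Si](C)(C)OC/C(I)=C/CBr | intermediate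
22 | sodium (Z)-enolate of imide 16 | [Na+].[O-]/C(=C\CC/C(C)=C/CC/C(C)=C\CCCl)N1[C@@H](Cc2ccccc2)COC1=O | intermediate
23 | (S)-4-benzyl-3-[(2R,5E,9Z)-2-{(Z)-4-[(tert-butyldimethylsilyl)oxy]-3-iodobut-2-en-1-yl}-12-chloro-5,9-dimethyldodeca-5,9-dienoyl]oxazolidin-2-one | O=C1OC[C@H](Cc2ccccc2)N1C(=O)[C@@H](C/C=C(/CO[Si](C)(C)C(C)(C)C)I)CC/C(C)=C/CC/C(C)=C\CCCl | intermediate
24 | (2R,5E,9Z)-2-{(Z)-4-[(tert-butyldimethylsilyl)oxy]-3-iodobut-2-en-1-yl}-12-chloro-5,9-dimethyldodeca-5,9-dienoic acid | OC(=O)[C@@H](C/C=C(/CO[Si](C)(C)C(C)(C)C)I)CC/C(C)=C/CC/C(C)=C\CCCl | intermediate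
25 | (2R,5E,9Z)-2-{(Z)-4-[(tert-butyldimethylsilyl)oxy]-3-iodobut-2-en-1-yl}-12-chloro-N-methoxy-N,5,9-trimethyldodeca-5,9-dienamide | CON(C)C(=O)[C@@H](C/C=C(/CO[Si](C)(C)C(C)(C)C)I)CC/C(C)=C/CC/C(C)=C\CCCl | intermediate
26 | 5-bromo-2-methylpent-2-ene | CC(C)=CCCBr | starting material
27 | (4-methylpent-3-en-1-yl)magnesium bromide | CC(C)=CCC[Mg]Br | intermediate
28 | (7R,10E,14Z)-7-{(Z)-4-[(tert-butyldimethylsilyl)oxy]-3-iodobut-2-en-1-yl}-17-chloro-2,10,14-trimethylheptadeca-2,10,14-trien-6-one | CC(C)=CCCC(=O)[C@@H](C/C=C(/CO[Si](C)(C)C(C)(C)C)I)CC/C(C)=C/CC/C(C)=C\CCCl | intermediate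
29 | tert-butyl{[(2Z,5R,8E,12Z)-15-chloro-2-iodo-8,12-dimethyl-5-(6-methylhepta-1,5-dien-2-yl)pentadeca-2,8,12-trien-1-yl]oxy}dimethylsilane | C=C(CCC=C(C)C)[C@@H](C/C=C(/CO[Si](C)(C)C(C)(C)C)I)CC/C(C)=C/CC/C(C)=C\CCCl | intermediate
30 | tert-butyl{[(2Z,5R,8E,12Z)-2,15-diiodo-8,12-dimethyl-5-(6-methylhepta-1,5-dien-2-yl)pentadeca-2,8,12-trien-1-yl]oxy}dimethylsilane | C=C(CCC=C(C)C)[C@@H](C/C=C(/CO[Si](C)(C)C(C)(C)C)I)CC/C(C)=C/CC/C(C)=C\CCI | intermediate
31 | {(3Z,7E,11R,13Z)-15-[(tert-butyldimethylsilyl)oxy]-14-iodo-4,8-dimethyl-11-(6-methylhepta-1,5-dien-2-yl)pentadeca-3,7,13-trien-1-yl}zinc iodide | C=C(CCC=C(C)C)[C@@H](C/C=C(/CO[Si](C)(C)C(C)(C)C)I)CC/C(C)=C/CC/C(C)=C\CC[Zn]I | intermediate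
32 | tert-butyldimethylsilyl ether of the target: (1R,3E,7Z,11E)-4-{[(tert-butyldimethylsilyl)oxy]methyl}-8,12-dimethyl-1-(6-methylhepta-1,5-dien-2-yl)cyclotetradeca-3,7,11-triene (atom labels of the remark) | C=C(CCC=C(C)C)[C@H]1C/C=C(/CO[Si](C)(C)C(C)(C)C)CC/C=C(/C)CC/C=C(\C)CC1 | intermediate
33 | [(1E,4Z,8E,12R)-5,9-dimethyl-12-(6-methylhepta-1,5-dien-2-yl)cyclotetradeca-1(14),4,8-trien-1-yl]methanol, i.e. the (1R,3E,7Z,11E)-4-(hydroxymethyl) triene in the atom labels of the remark | C=C(CCC=C(C)C)[C@H]1C/C=C(/CO)CC/C=C(/C)CC/C=C(\C)CC1 | target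

Total step count: 20.
Longest linear sequence: 14 steps (steps 4 to 9, then 13 to 20, from 3-methylanisole 8).

Steps most likely to fail

Step 19, ring closure. Intermolecular coupling to oligomers, protonolysis of the alkylzinc during the long addition, or β-hydride elimination may outrun cyclisation. The fallback is a nickel-catalysed reductive cross-electrophile macrocyclisation, which needs no preformed organometallic. Diiodide 30 would be added slowly to NiBr2(dme)/4,4′-di-tert-butyl-2,2′-bipyridine and Mn powder in N,N-dimethylacetamide at high dilution. The alkenyl iodide would be taken up by oxidative addition at nickel and the alkyl iodide as a radical captured at the same metal. The C7=C8 geometry would have to be checked, because a homoallylic radical can close reversibly to a cyclopropylcarbinyl radical. The fallback sets out from 30 and returns to the route at 32 with no new compound (F0).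

Step 17, methylenation. Enolisation of the α-branched ketone may erode the C1 configuration, or the hindered carbonyl may react incompletely. The fallback is a Peterson olefination in two operations. Ketone 28 would be treated with Me3SiCH2MgCl/CeCl3 in THF at −78 °C, where the organocerium adds without enolising, to give the β-hydroxysilane tertiary alcohol F1. KH in THF would then trigger syn-elimination of the silanolate, and the route is rejoined at 29.

Step 11, hydroalumination–iodination. Hydride delivery to the wrong alkyne carbon, or β-elimination of the silyloxy group from the alkenylalanate to an allene, may compete. The fallback is a hydroxyl-directed, ruthenium-catalysed trans-hydrostannation in which the free hydroxyl sits next to the future C4. It sets out from but-2-yne-1,4-diol 17 and replaces steps 10 and 11. Diol 17 would be monoacetylated (Ac2O, pyridine) to 4-hydroxybut-2-yn-1-yl acetate F2. Hydrostannation (Bu3SnH, [(C5Me5)RuCl]4, CH2Cl2) would give (Z)-4-hydroxy-3-(tributylstannyl)but-2-en-1-yl acetate F3. Iododestannylation with retention (I2, CH2Cl2, 0 °C) would give (Z)-4-hydroxy-3-iodobut-2-en-1-yl acetate F4. Silylation (t-BuMe2SiCl, imidazole) would give (Z)-4-[(tert-butyldimethylsilyl)oxy]-3-iodobut-2-en-1-yl acetate F5. Deacetylation (K2CO3, MeOH) would rejoin the route at 20.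

Further compounds

F0 | step 19 | none | none
F1 | step 17 | (7R,10E,14Z)-7-{(Z)-4-[(tert-butyldimethylsilyl)oxy]-3-iodobut-2-en-1-yl}-17-chloro-2,10,14-trimethyl-6-[(trimethylsilyl)methyl]heptadeca-2,10,14-trien-6-ol (mixture at the carbinol carbon) | CC(C)=CCCC(O)(C[Si](C)(C)C)[C@@H](C/C=C(/CO[Si](C)(C)C(C)(C)C)I)CC/C(C)=C/CC/C(C)=C\CCCl
F2 | step 11 | 4-hydroxybut-2-yn-1-yl acetate | CC(=O)OCC#CCO
F3 | step 11 | (Z)-4-hydroxy-3-(tributylstannyl)but-2-en-1-yl acetate | CCCC[Sn](CCCC)(CCCC)/C(CO)=C\COC(C)=O
F4 | step 11 | (Z)-4-hydroxy-3-iodobut-2-en-1-yl acetate | OC/C(I)=C/COC(C)=O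
F5 | step 11 | (Z)-4-[(tert-butyldimethylsilyl)oxy]-3-iodobut-2-en-1-yl acetate | CC(C)(C)[Si](C)(C)OC/C(I)=C/COC(C)=O
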